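**Plan**
- Retrosynthesis: the two O–S bonds and three benzyl ethers are cut first. Ring A is then opened at C1–C2 and C4–C5, after restoring carboxyl groups on C2 and C4. This leaves a C2–C3–C4 ketodiester and a C1–C6–C5 ynoate whose C1 already carries the ring B oxygen. The ynoate is cut at O–C1 and C6–C5 into a ring B phenol, trichloroethylene and methyl chloroformate.
- Enabling feature: ring A is a 1,3,5-trioxygenated benzene (ether oxygen on C1, sulfate on C3, hydroxyl on C5). C1 is therefore at the carboxyl oxidation level of the aryloxy-bearing carbon of a 3-aryloxypropiolate, the C3 oxygen is the ketone of acetonedicarboxylate, and the C5 oxygen is the propiolate ester carbonyl.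
- Forward: ring B comes ready-made from phloroglucinaldehyde and is adjusted (4-O-MOM, 2,6-di-O-benzyl, Baeyer–Villiger to the phenol). The ynoate is attached to the new phenol oxygen. Ring A is the only ring formed, by a [3+3] Michael–Claisen annulation.
- The two ester groups left on ring A make its hydroxyls unequal. One is benzylated, the esters are removed, the MOM group is cleaved, both free phenols are sulfated and the benzyl groups are hydrogenolysed.
- Stereochemistry: the target has no stereocentre and no configured double bond, so nothing has to be set; alkene geometries in two intermediates are transient.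

Key step: step 6

Assumption: the sulfate monoesters of the benzylated bis-sulfate and of the target are written as free acids, as in the target formula; in practice both would be handled as sodium salts after counter-ion exchange on work-up, which differ from the drawn compounds only by the cation.

**Route**

Step 1
Reactants: 1 2,4,6-trihydroxybenzaldehyde
Product: 2 2,6-dihydroxy-4-(methoxymethoxy)benzaldehyde
Conditions: MOMCl (1.0 equiv), K2CO3 (1.1 equiv), acetone, 0 °C to rt
Reagents that add atoms: chloromethyl methyl ether (MOMCl), COCCl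
Why: Williamson-type O-alkylation under weak base; the 4-hydroxyl (para to the formyl group, unhindered and outside the carbonyl hydrogen bond) is the most acidic and accessible phenol, so one equivalent of MOMCl should etherify it preferentially, any bis-MOM ether being removed by chromatography.

Step 2
Reactants: 2 2,6-dihydroxy-4-(methoxymethoxy)benzaldehyde
Product: 3 2,6-bis(benzyloxy)-4-(methoxymethoxy)benzaldehyde
Conditions: BnBr (2.4 equiv), K2CO3, DMF, 60 °C
Reagents that add atoms: benzyl bromide, BrCc1ccccc1
Why: Williamson etherification; in warm DMF both chelated ortho phenols should be O-alkylated, the formyl group deactivating the ring against C-benzylation and the MOM acetal being inert to base.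

Step 3
Reactants: 3 2,6-bis(benzyloxy)-4-(methoxymethoxy)benzaldehyde
Product: 5 2,6-bis(benzyloxy)-4-(methoxymethoxy)phenol, via aryl formate 4 (not isolated)
Conditions: mCPBA (1.2 equiv), CH2Cl2, 0 °C to rt; then K2CO3 (cat.), MeOH, rt
Reagents that add atoms: meta-chloroperoxybenzoic acid (mCPBA), OOC(=O)c1cccc(Cl)c1
Why: Baeyer–Villiger (Dakin-type) oxidation; the trialkoxyphenyl group migrates in preference to hydrogen in the Criegee adduct to give the aryl formate, which mild methanolysis should cleave to the phenol without touching MOM or benzyl ethers.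

Step 4
Reactants: 5 2,6-bis(benzyloxy)-4-(methoxymethoxy)phenol; 6 trichloroethylene
Product: 7 1,3-bis(benzyloxy)-2-{[(E)-1,2-dichloroethenyl]oxy}-5-(methoxymethoxy)benzene
Conditions: K2CO3, DMF, 70 °C, argon
Reagents that add atoms: none
Why: Base-mediated addition of a phenoxide to dichloroacetylene generated in situ from trichloroethylene (trans addition, then protonation) should give the (E)-1,2-dichlorovinyl aryl ether, a known entry to aryl ynol ethers that tolerates 2,6-disubstituted phenols.

Step 5
Reactants: 7 1,3-bis(benzyloxy)-2-{[(E)-1,2-dichloroethenyl]oxy}-5-(methoxymethoxy)benzene; 8 methyl chloroformate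
Product: 11 methyl 3-[2,6-bis(benzyloxy)-4-(methoxymethoxy)phenoxy]propiolate, via aryl chloroethynyl ether 9 (not isolated), via lithium aryloxyacetylide 10 (not isolated)
Conditions: n-BuLi (2.2 equiv), THF, −78 to −40 °C; then ClCO2Me, −78 °C
Reagents that add atoms: none
Why: Ynol ether synthesis from a dichlorovinyl ether followed by acetylide C-acylation; deprotonation and loss of LiCl give the chloroalkyne, chlorine–lithium exchange gives the lithium aryloxyacetylide, and the chloroformate traps it at −78 °C, where ortho- or benzylic lithiation of the ethers should not compete.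

Step 6
Reactants: 11 methyl 3-[2,6-bis(benzyloxy)-4-(methoxymethoxy)phenoxy]propiolate; 12 dimethyl 3-oxopentanedioate
Product: 14 dimethyl 4-[2,6-bis(benzyloxy)-4-(methoxymethoxy)phenoxy]-2,6-dihydroxyisophthalate, via acyclic Michael adduct 13 (not isolated)
Conditions: NaH (2.5 equiv), THF, 0 °C to 50 °C; cold dilute aq. HCl quench
Reagents that add atoms: none
Why: Proposed new method: the sodium enolate of 12 should add through one methylene carbon to the alkyne carbon of 11 that bears the aryloxy group, the only position polarised for conjugate attack, and the resulting allenoate is protonated by the acidic C–H of the adduct to give enoate 13, held as its delocalised enolate. Deprotonation of the second methylene and E/Z equilibration of the enoate through the extended enolate then allow a 6-exo-trig Claisen (Dieckmann-type) attack of that carbon on the propiolate-derived ester carbonyl, and loss of methoxide with enolisation closes ring A as the bis-phenoxide of 14. The closest known reaction is the NaH-mediated Michael–Claisen [3+3] benzannulation of acetonedicarboxylates with alkyl- and aryl-substituted alkynoates to 2,4-dihydroxyisophthalates; conjugate addition of nucleophiles to 3-alkoxypropiolates is known separately. No stereocentre is formed. The step needs regioselective first attack (secured by the push–pull polarisation of the ynoate), C- over O-acylation (a 2-pyranone formed through oxygen should be reopened by the liberated methoxide and drain to the aromatic phenoxide) and retention of the aryl ether (hydride is not nucleophilic and the enolate form of 13 is no acceptor for a second addition–elimination).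

Step 7
Reactants: 14 dimethyl 4-[2,6-bis(benzyloxy)-4-(methoxymethoxy)phenoxy]-2,6-dihydroxyisophthalate
Product: 15 dimethyl 6-(benzyloxy)-4-[2,6-bis(benzyloxy)-4-(methoxymethoxy)phenoxy]-2-hydroxyisophthalate
Conditions: BnBr (1.05 equiv), K2CO3, DMF, rt to 40 °C
Reagents that add atoms: benzyl bromide, BrCc1ccccc1
Why: Williamson etherification with one equivalent of halide; the hydroxyl next to the ring hydrogen is far more accessible than the one buried between two chelating ester groups, so monoalkylation should occur there and mark the hydroxyl that stays free in the target.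

Step 8
Reactants: 15 dimethyl 6-(benzyloxy)-4-[2,6-bis(benzyloxy)-4-(methoxymethoxy)phenoxy]-2-hydroxyisophthalate
Product: 17 3-(benzyloxy)-5-[2,6-bis(benzyloxy)-4-(methoxymethoxy)phenoxy]phenol, via isophthalic diacid 16 (not isolated)
Conditions: KOH, DMSO/H2O, 100 °C; then AcOH to pH 4, 70 °C
Reagents that add atoms: none
Why: Saponification followed by protodecarboxylation; each carboxyl group is ortho/para to three oxygen substituents, so the acids should lose CO2 by ipso-protonation on gentle heating, as phloroglucinol- and orsellinic-type acids do, while the MOM acetal, the benzyl ethers and the diaryl ether survive.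

Step 9
Reactants: 17 3-(benzyloxy)-5-[2,6-bis(benzyloxy)-4-(methoxymethoxy)phenoxy]phenol
Product: 18 3,5-bis(benzyloxy)-4-[3-(benzyloxy)-5-hydroxyphenoxy]phenol
Conditions: conc. HCl (cat.), MeOH/THF, 50 °C
Reagents that add atoms: none
Why: Acid-catalysed acetal exchange (MOM ether cleavage) in methanol should free the ring B phenol and trap the formaldehyde unit as dimethoxymethane, benzyl ethers and the diaryl ether being stable to dilute acid.

Step 10
Reactants: 18 3,5-bis(benzyloxy)-4-[3-(benzyloxy)-5-hydroxyphenoxy]phenol
Product: 19 3-(benzyloxy)-5-[2,6-bis(benzyloxy)-4-(sulfooxy)phenoxy]phenyl hydrogen sulfate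
Conditions: SO3·pyridine (6 equiv), pyridine, 50 °C; aq. NaHCO3 work-up
Reagents that add atoms: sulfur trioxide–pyridine complex, O=S(=O)([O-])[n+]1ccccc1
Why: O-Sulfation of phenols with an amine–SO3 complex; both free hydroxyls are unhindered and should be converted into aryl sulfate monoesters while the benzyl ethers mask the three hydroxyls that must remain free.

Step 11
Reactants: 19 3-(benzyloxy)-5-[2,6-bis(benzyloxy)-4-(sulfooxy)phenoxy]phenyl hydrogen sulfate
Product: 20 3-[2,6-dihydroxy-4-(sulfooxy)phenoxy]-5-hydroxyphenyl hydrogen sulfate (CNP0460023.0)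
Conditions: H2 (1 atm), Pd/C, MeOH/H2O, rt
Reagents that add atoms: none
Why: Catalytic hydrogenolysis of benzyl aryl ethers over Pd/C under neutral conditions should cleave the three O–benzyl bonds of the pyridine-free sodium salt, aryl sulfate monoester salts and the diaryl ether not being reduced.

**Compound list**

1 | 2,4,6-trihydroxybenzaldehyde | O=Cc1c(O)cc(O)cc1O | starting material
2 | 2,6-dihydroxy-4-(methoxymethoxy)benzaldehyde | O=Cc1c(O)cc(OCOC)cc1O | intermediate
3 | 2,6-bis(benzyloxy)-4-(methoxymethoxy)benzaldehyde | O=Cc1c(OCc2ccccc2)cc(OCOC)cc1OCc1ccccc1 | intermediate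
4 | 2,6-bis(benzyloxy)-4-(methoxymethoxy)phenyl formate | O=COc1c(OCc2ccccc2)cc(OCOC)cc1OCc1ccccc1 | intermediate (not isolated)
5 | 2,6-bis(benzyloxy)-4-(methoxymethoxy)phenol | Oc1c(OCc2ccccc2)cc(OCOC)cc1OCc1ccccc1 | intermediate
6 | trichloroethylene | ClC=C(Cl)Cl | starting material
7 | 1,3-bis(benzyloxy)-2-{[(E)-1,2-dichloroethenyl]oxy}-5-(methoxymethoxy)benzene | Cl/C=C(/Cl)Oc1c(OCc2ccccc2)cc(OCOC)cc1OCc1ccccc1 | intermediate
8 | methyl chloroformate | COC(=O)Cl | starting material
9 | 1,3-bis(benzyloxy)-2-[(chloroethynyl)oxy]-5-(methoxymethoxy)benzene | ClC#COc1c(OCc2ccccc2)cc(OCOC)cc1OCc1ccccc1 | intermediate (not isolated)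
10 | {[2,6-bis(benzyloxy)-4-(methoxymethoxy)phenoxy]ethynyl}lithium | [Li]C#COc1c(OCc2ccccc2)cc(OCOC)cc1OCc1ccccc1 | intermediate (not isolated)
11 | methyl 3-[2,6-bis(benzyloxy)-4-(methoxymethoxy)phenoxy]propiolate | COC(=O)C#COc1c(OCc2ccccc2)cc(OCOC)cc1OCc1ccccc1 | intermediate
12 | dimethyl 3-oxopentanedioate | COC(=O)CC(=O)CC(=O)OC | starting material
13 | dimethyl 2-{(E)-1-[2,6-bis(benzyloxy)-4-(methoxymethoxy)phenoxy]-3-methoxy-3-oxoprop-1-en-1-yl}-3-oxopentanedioate (present as its sodium enolate; the C2 centre is racemic and labile) | COC(=O)/C=C(/Oc1c(OCc2ccccc2)cc(OCOC)cc1OCc1ccccc1)C(C(=O)OC)C(=O)CC(=O)OC | intermediate (not isolated)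
14 | dimethyl 4-[2,6-bis(benzyloxy)-4-(methoxymethoxy)phenoxy]-2,6-dihydroxyisophthalate | COC(=O)c1c(O)cc(Oc2c(OCc3ccccc3)cc(OCOC)cc2OCc2ccccc2)c(C(=O)OC)c1O | intermediate
15 | dimethyl 6-(benzyloxy)-4-[2,6-bis(benzyloxy)-4-(methoxymethoxy)phenoxy]-2-hydroxyisophthalate | COC(=O)c1c(OCc2ccccc2)cc(Oc2c(OCc3ccccc3)cc(OCOC)cc2OCc2ccccc2)c(C(=O)OC)c1O | intermediate
16 | 6-(benzyloxy)-4-[2,6-bis(benzyloxy)-4-(methoxymethoxy)phenoxy]-2-hydroxyisophthalic acid (formed as its potassium salt) | O=C(O)c1c(OCc2ccccc2)cc(Oc2c(OCc3ccccc3)cc(OCOC)cc2OCc2ccccc2)c(C(=O)O)c1O | intermediate (not isolated)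
17 | 3-(benzyloxy)-5-[2,6-bis(benzyloxy)-4-(methoxymethoxy)phenoxy]phenol | Oc1cc(OCc2ccccc2)cc(Oc2c(OCc3ccccc3)cc(OCOC)cc2OCc2ccccc2)c1 | intermediate
18 | 3,5-bis(benzyloxy)-4-[3-(benzyloxy)-5-hydroxyphenoxy]phenol | Oc1cc(OCc2ccccc2)cc(Oc2c(OCc3ccccc3)cc(O)cc2OCc2ccccc2)c1 | intermediate
19 | 3-(benzyloxy)-5-[2,6-bis(benzyloxy)-4-(sulfooxy)phenoxy]phenyl hydrogen sulfate | O=S(=O)(O)Oc1cc(OCc2ccccc2)cc(Oc2c(OCc3ccccc3)cc(OS(=O)(=O)O)cc2OCc2ccccc2)c1 | intermediate
20 | 3-[2,6-dihydroxy-4-(sulfooxy)phenoxy]-5-hydroxyphenyl hydrogen sulfate (CNP0460023.0) | O=S(=O)(O)Oc1cc(O)cc(Oc2c(O)cc(OS(=O)(=O)O)cc2O)c1 | target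

**Count**

Total steps: 11. Longest linear sequence: 11 steps (1 to 20); compounds 6, 8 and 12 enter as purchased reactants.

**Steps most likely to fail**

Step 6. The conjugate addition may be followed by expulsion of the aryloxide (addition–elimination at the push–pull carbon), or cyclisation through oxygen may not revert, so that ring A does not close with the ether intact. The fallback uses known chemistry and gives up the annulation; it sets out from 5 and comes back at 18. Commercial 5-bromobenzene-1,3-diol F1 is monobenzylated (BnBr, K2CO3, DMF; the diol is symmetric, so only the degree of alkylation must be controlled) to 3-(benzyloxy)-5-bromophenol F2. MOMCl with i-Pr2NEt converts this into 1-(benzyloxy)-3-bromo-5-(methoxymethoxy)benzene F3. Ullmann-type diaryl ether coupling of F3 with phenol 5 (CuI, picolinic acid, K3PO4, DMSO, 90 °C, conditions suited to ortho,ortho'-disubstituted phenols) should give 1,3-bis(benzyloxy)-2-[3-(benzyloxy)-5-(methoxymethoxy)phenoxy]-5-(methoxymethoxy)benzene F4. Cleavage of both MOM groups (HCl, MeOH/THF, 50 °C) then gives 18.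

Step 7. Alkylation may occur at the hydroxyl between the esters or twice, that is, regiocontrol in the monobenzylation may be lost. The fallback sets out from 14 and comes back at 17. The esters are removed first (KOH, DMSO/H2O, 100 °C; AcOH to pH 4, 70 °C), through 4-[2,6-bis(benzyloxy)-4-(methoxymethoxy)phenoxy]-2,6-dihydroxyisophthalic acid F5, to give 5-[2,6-bis(benzyloxy)-4-(methoxymethoxy)phenoxy]benzene-1,3-diol F6. Its two hydroxyls are equivalent by symmetry, so benzylation with a slight deficit of BnBr (K2CO3, DMF) should give 17 with only over-alkylation to control; unreacted F6 is recycled.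

Step 8. Hydrolysis may stall at a mono-ester, because both esters are flanked by two ortho substituents and sit next to a phenoxide, and more forcing conditions may erode the MOM acetal. The fallback changes the spectator esters; it sets out from 11 and 12 and comes back at 16. Compound 12 is transesterified with allyl alcohol (DMAP cat., toluene, reflux, removal of methanol) to diallyl 3-oxopentanedioate F7. Annulation of F7 with 11 under the conditions of step 6 should pass through diallyl 2-{(E)-1-[2,6-bis(benzyloxy)-4-(methoxymethoxy)phenoxy]-3-methoxy-3-oxoprop-1-en-1-yl}-3-oxopentanedioate F8 to diallyl 4-[2,6-bis(benzyloxy)-4-(methoxymethoxy)phenoxy]-2,6-dihydroxyisophthalate F9. Monobenzylation as in step 7 gives diallyl 6-(benzyloxy)-4-[2,6-bis(benzyloxy)-4-(methoxymethoxy)phenoxy]-2-hydroxyisophthalate F10. Pd(PPh3)4 (cat.) with morpholine in THF at room temperature then removes both allyl groups under neutral conditions, through a π-allyl complex of palladium, to give diacid 16, which is decarboxylated as in the second half of step 8.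

**Further compounds**

F1 | step 6 | 5-bromobenzene-1,3-diol | Oc1cc(O)cc(Br)c1
F2 | step 6 | 3-(benzyloxy)-5-bromophenol | Oc1cc(Br)cc(OCc2ccccc2)c1
F3 | step 6 | 1-(benzyloxy)-3-bromo-5-(methoxymethoxy)benzene | COCOc1cc(Br)cc(OCc2ccccc2)c1
F4 | step 6 | 1,3-bis(benzyloxy)-2-[3-(benzyloxy)-5-(methoxymethoxy)phenoxy]-5-(methoxymethoxy)benzene | COCOc1cc(OCc2ccccc2)cc(Oc2c(OCc3ccccc3)cc(OCOC)cc2OCc2ccccc2)c1
F5 | step 7 | 4-[2,6-bis(benzyloxy)-4-(methoxymethoxy)phenoxy]-2,6-dihydroxyisophthalic acid | O=C(O)c1c(O)cc(Oc2c(OCc3ccccc3)cc(OCOC)cc2OCc2ccccc2)c(C(=O)O)c1O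
F6 | step 7 | 5-[2,6-bis(benzyloxy)-4-(methoxymethoxy)phenoxy]benzene-1,3-diol | Oc1cc(O)cc(Oc2c(OCc3ccccc3)cc(OCOC)cc2OCc2ccccc2)c1
F7 | step 8 | diallyl 3-oxopentanedioate | C=CCOC(=O)CC(=O)CC(=O)OCC=C
F8 | step 8 | diallyl 2-{(E)-1-[2,6-bis(benzyloxy)-4-(methoxymethoxy)phenoxy]-3-methoxy-3-oxoprop-1-en-1-yl}-3-oxopentanedioate | COC(=O)/C=C(/Oc1c(OCc2ccccc2)cc(OCOC)cc1OCc1ccccc1)C(C(=O)OCC=C)C(=O)CC(=O)OCC=C
F9 | step 8 | diallyl 4-[2,6-bis(benzyloxy)-4-(methoxymethoxy)phenoxy]-2,6-dihydroxyisophthalate | C=CCOC(=O)c1c(O)cc(Oc2c(OCc3ccccc3)cc(OCOC)cc2OCc2ccccc2)c(C(=O)OCC=C)c1O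
F10 | step 8 | diallyl 6-(benzyloxy)-4-[2,6-bis(benzyloxy)-4-(methoxymethoxy)phenoxy]-2-hydroxyisophthalate | C=CCOC(=O)c1c(OCc2ccccc2)cc(Oc2c(OCc3ccccc3)cc(OCOC)cc2OCc2ccccc2)c(C(=O)OCC=C)c1O
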